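A direct plan would condense 2'-hydroxy-5'-methoxyacetophenone A1 with 3,4,5-trimethoxybenzaldehyde A2 to the chalcone A3, close ring C oxidatively (I2, DMSO) to 6,3',4',5'-tetramethoxyflavone A4, and add the C5 methoxy group last by a C4=O-directed, metal-catalysed C–H methoxylation with the N-methoxy bis(sulfonyl)imide A5. Its weakest steps would be:
(a) the late C5–H methoxylation: a C–O bond formation without close precedent on a flavone, run on the most valuable intermediate, with two electron-rich arenes exposed to an oxidising metal centre;
(b) the separate synthesis of A5, which would add nothing to the skeleton and exist only to serve (a);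
(c) the oxidative closure of A3 in hot DMSO, where iodine and HI could iodinate or demethylate the polymethoxyarenes.
The plan would also buy ring A with the wrong oxygenation and mend it at the end.

**Plan of the new route.** The retrosynthesis cuts ring C at both of its bonds to ring A (C8a–O1 and C4a–C4) and at O1–C2. This leads back to 3,4-dimethoxybenzyne (ring A) and 3-(3,4,5-trimethoxyphenyl)propynoic acid (ring B, C2 to C4 and both ring-C oxygens). Rings A and B are bought fully oxygenated; ring C is the only ring made and arises in one operation. The enabling feature is that C8a(O1), C4a(C4), C5(OMe) and C6(OMe) are contiguous in ring A. The triple bond C4a≡C8a therefore has a methoxy group on one flank only, which sends oxygen to C8a and the acyl carbon to C4a. No C–H oxidation, oxidative closure or purpose-made reagent remains, and the chromone core appears only in the target.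

Key step: step 5

Assumption: 2,3-dimethoxyphenol, isopropyl isocyanate and 5-ethynyl-1,2,3-trimethoxybenzene are taken as catalogue compounds. The target has no stereocentre, so nothing has to be set.

Step 1
Reactants: 1 2,3-dimethoxyphenol; 2 isopropyl isocyanate
Product: 3 2,3-dimethoxyphenyl N-isopropylcarbamate
Conditions: iPrNCO (1.5 equiv), Et3N (0.2 equiv), CH2Cl2, rt, 16 h
Reagents that add atoms: 2 isopropyl isocyanate, CC(C)N=C=O
Why: Base-catalysed addition of the phenol O–H to the isocyanate gives the N-monoalkyl carbamate, which is the directing group for the ortho-metalation and can later be removed by E1cB cleavage.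

Step 2
Reactants: 3 2,3-dimethoxyphenyl N-isopropylcarbamate
Product: 6 2,3-dimethoxy-6-(trimethylsilyl)phenyl N-isopropylcarbamate, via N-silyl carbamate 4 (not isolated), via disilyl carbamate 5 (not isolated)
Conditions: TBSOTf (1.1 equiv), TMEDA (1.1 equiv), Et2O, 0 °C to rt; then TMEDA (2 equiv), n-BuLi (2 equiv), −78 °C, 4 h; then TMSCl (3.5 equiv), −78 °C to rt; aq. NaHSO4
Reagents that add atoms: chlorotrimethylsilane, C[Si](C)(C)Cl
Why: Directed ortho-metalation (Snieckus type) of the carbamate whose N–H is masked in the flask as the N-silyl derivative 4, which prevents N-deprotonation and slows the anionic ortho-Fries shift; C6 is the only free position ortho to the carbamate and the carbamate outranks the methoxy groups as director, so silicon should enter at C6 alone, and the N–Si bond of 5 is hydrolysed on acidic work-up.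

Step 3
Reactants: 6 2,3-dimethoxy-6-(trimethylsilyl)phenyl N-isopropylcarbamate
Product: 8 2,3-dimethoxy-6-(trimethylsilyl)phenyl trifluoromethanesulfonate, via silylphenol 7 (not isolated)
Conditions: Et2NH (1.5 equiv), DBU (1.5 equiv), MeCN, 40 °C; then PhNTf2 (1.5 equiv), rt
Reagents that add atoms: N-phenylbis(trifluoromethanesulfonimide), O=S(=O)(N(c1ccccc1)S(=O)(=O)C(F)(F)F)C(F)(F)F
Why: DBU removes the carbamate N–H and E1cB loss of isopropyl isocyanate (trapped by Et2NH as a urea) frees the phenoxide of 7, which is O-sulfonylated in the same flask by PhNTf2 under conditions mild enough to keep the aryl–silicon bond (one-pot carbamate cleavage and triflation).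

Step 4
Reactants: 9 5-ethynyl-1,2,3-trimethoxybenzene
Product: 10 3-(3,4,5-trimethoxyphenyl)prop-2-ynoic acid
Conditions: n-BuLi (1.1 equiv), THF, −78 °C, 30 min; CO2 (gas), −78 °C to 0 °C; aq. HCl (1 M), 0 °C
Reagents that add atoms: carbon dioxide, O=C=O
Why: Carboxylation of a lithium acetylide; the alkyne C–H is the only acidic site and the lithium carboxylate formed is inert to further attack.

Step 5
Reactants: 8 2,3-dimethoxy-6-(trimethylsilyl)phenyl trifluoromethanesulfonate (1.5 equiv); 10 3-(3,4,5-trimethoxyphenyl)prop-2-ynoic acid
Product: 13 Cerosilin B (5,6-dimethoxy-2-(3,4,5-trimethoxyphenyl)-4H-chromen-4-one), via 3,4-dimethoxybenzyne 11 (not isolated), via hydroxyaryl ynone 12 (not isolated)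
Conditions: CsF (4 equiv), THF, 125 °C (sealed tube), 24 h, under argon
Reagents that add atoms: none
Why: Fluoride strips SiMe3 from 8 and triflate leaves from the neighbouring carbon to give aryne 11, while CsF turns 10 into its caesium carboxylate and stores the proton as bifluoride. The carboxylate oxygen adds to the aryne carbon remote from the methoxy groups (future C8a), because the methoxy group at future C5 distorts the aryne towards attack there and stabilises by induction the aryl anion that develops beside it at future C4a, and the C6 methoxy group, nearer to C4a than to C8a, acts in the same sense; this answers the only regiochemical question of the synthesis. The aryl anion then attacks the adjacent ester carbonyl (4-exo-trig) and the strained benzoxete alkoxide opens by C–O cleavage to the phenoxide of ynone 12, an intramolecular O-to-C acyl shift that should outrun both proton capture and conjugate addition to the linear alkynoate. Ring C closes by 6-endo-dig oxa-Michael addition of this phenoxide to the ynone β-carbon, which gives a carbonyl-stabilised allenolate that takes the proton back at C3, whereas the 5-exo-dig mode to an aurone would need an unstabilised vinyl anion in this aprotic medium. The closest known reaction type is the fluoride-induced insertion of arynes into the C–O bond of carboxylic acids to give ortho-hydroxyaryl ketones, which with 3-arylpropynoic acids runs on to flavones, and 3-methoxybenzyne is known to give the 2-hydroxy-6-methoxyaryl ketone pattern needed here. No stereocentre is formed.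

## Compound list
1 | 2,3-dimethoxyphenol | COc1cccc(O)c1OC | starting material
2 | isopropyl isocyanate | CC(C)N=C=O | starting material
3 | 2,3-dimethoxyphenyl N-isopropylcarbamate | COc1cccc(OC(=O)NC(C)C)c1OC | intermediate
4 | 2,3-dimethoxyphenyl N-(tert-butyldimethylsilyl)-N-isopropylcarbamate (not isolated) | COc1cccc(OC(=O)N(C(C)C)[Si](C)(C)C(C)(C)C)c1OC | intermediate
5 | 2,3-dimethoxy-6-(trimethylsilyl)phenyl N-(tert-butyldimethylsilyl)-N-isopropylcarbamate (not isolated) | COc1ccc([Si](C)(C)C)c(OC(=O)N(C(C)C)[Si](C)(C)C(C)(C)C)c1OC | intermediate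
6 | 2,3-dimethoxy-6-(trimethylsilyl)phenyl N-isopropylcarbamate | COc1ccc([Si](C)(C)C)c(OC(=O)NC(C)C)c1OC | intermediate
7 | 2,3-dimethoxy-6-(trimethylsilyl)phenol (not isolated) | COc1ccc([Si](C)(C)C)c(O)c1OC | intermediate
8 | 2,3-dimethoxy-6-(trimethylsilyl)phenyl trifluoromethanesulfonate | COc1ccc([Si](C)(C)C)c(OS(=O)(=O)C(F)(F)F)c1OC | intermediate
9 | 5-ethynyl-1,2,3-trimethoxybenzene | COc1cc(C#C)cc(OC)c1OC | starting material
10 | 3-(3,4,5-trimethoxyphenyl)prop-2-ynoic acid | COc1cc(C#CC(=O)O)cc(OC)c1OC | intermediate
11 | 3,4-dimethoxybenzyne (1,2-didehydro-3,4-dimethoxybenzene, not isolated) | COC1=C(OC)C#CC=C1 | intermediate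
12 | 1-(6-hydroxy-2,3-dimethoxyphenyl)-3-(3,4,5-trimethoxyphenyl)prop-2-yn-1-one (not isolated) | COc1ccc(O)c(C(=O)C#Cc2cc(OC)c(OC)c(OC)c2)c1OC | intermediate
13 | Cerosilin B, 5,6-dimethoxy-2-(3,4,5-trimethoxyphenyl)-4H-chromen-4-one (achiral) | COc1cc(-c2cc(=O)c3c(OC)c(OC)ccc3o2)cc(OC)c1OC | target

Total step count: 5. Longest linear sequence: 4 (steps 1, 2, 3 and 5); step 4 is the one-step second branch.

## Steps most likely to fail

**Step 5.** Three processes could compete with the intended cascade:
- proton capture by the aryl anion before the acyl shift (net O–H insertion, which stops at an aryl ester);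
- conjugate addition of that anion to the alkynoate;
- loss of CO2 from the propynoate at 125 °C before it meets the aryne.

The fallback gives up the aryne and forms the C4a–C4 bond by directed ortho-metalation; it sets out from 10 and comes back at 13 by way of 12. Acid 10 would be converted into its Weinreb amide, N-methoxy-N-methyl-3-(3,4,5-trimethoxyphenyl)prop-2-ynamide F1 (MeNHOMe·HCl, EDC·HCl, N-methylmorpholine, CH2Cl2). Commercial 3,4-dimethoxyphenol F2 would be protected as 4-(methoxymethoxy)-1,2-dimethoxybenzene F3 (MOMCl, iPr2NEt, CH2Cl2) and lithiated between its two oxygen directors (n-BuLi, THF, 0 °C). Acylation of this aryllithium with F1 at −78 °C would give 1-[2,3-dimethoxy-6-(methoxymethoxy)phenyl]-3-(3,4,5-trimethoxyphenyl)prop-2-yn-1-one F4. HCl in MeOH would free the phenol to give 12, and K2CO3 in acetone would close it in the 6-endo mode to 13.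

**Step 2.** Incomplete N-silylation would let butyllithium deprotonate nitrogen, or let the carbamoyl group migrate to carbon (anionic ortho-Fries shift) before the aryllithium is silylated. The fallback makes the C–Si bond by halogen–metal exchange without any carbamate; it sets out from 1 and comes back at 8. Ortho-selective bromination of 1 (tBuNH2, Br2, toluene, −78 °C) would give 6-bromo-2,3-dimethoxyphenol F5. O-Silylation with (Me3Si)2NH would give (6-bromo-2,3-dimethoxyphenoxy)trimethylsilane F6. n-BuLi at −78 °C would exchange bromine for lithium, the silyl group would shift from oxygen to carbon (retro-Brook rearrangement), and the lithium phenoxide of 7 so formed would be trapped in the same flask with Tf2O to give 8.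

**Step 3.** The phenoxide of 7 is flanked by OMe and SiMe3 and may be sulfonylated slowly, and long exposure to the amine bases may cost the silyl group by protodesilylation. The fallback reaches the same aryne from the regioisomeric precursor, whose phenoxide has only one ortho neighbour; it sets out from 2 and comes back at 11. Isocyanate 2 would be added to 3,4-dimethoxyphenol F2 to give 3,4-dimethoxyphenyl N-isopropylcarbamate F7. Silylation on nitrogen in the flask would give 3,4-dimethoxyphenyl N-(tert-butyldimethylsilyl)-N-isopropylcarbamate F8. Lithiation at C2, between the carbamate and the methoxy group, and TMSCl would give 3,4-dimethoxy-2-(trimethylsilyl)phenyl N-(tert-butyldimethylsilyl)-N-isopropylcarbamate F9, and acidic work-up 3,4-dimethoxy-2-(trimethylsilyl)phenyl N-isopropylcarbamate F10. Et2NH and DBU, then PhNTf2, would give, by way of 3,4-dimethoxy-2-(trimethylsilyl)phenol F11, the triflate 3,4-dimethoxy-2-(trimethylsilyl)phenyl trifluoromethanesulfonate F12. With CsF under the conditions of step 5, F12 would lose its two groups from the same two ring carbons as 8 and give aryne 11.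

## Further compounds
F1 | step 5 | N-methoxy-N-methyl-3-(3,4,5-trimethoxyphenyl)prop-2-ynamide | CON(C)C(=O)C#Cc1cc(OC)c(OC)c(OC)c1
F2 | step 5 | 3,4-dimethoxyphenol | COc1ccc(O)cc1OC
F3 | step 5 | 4-(methoxymethoxy)-1,2-dimethoxybenzene | COCOc1ccc(OC)c(OC)c1
F4 | step 5 | 1-[2,3-dimethoxy-6-(methoxymethoxy)phenyl]-3-(3,4,5-trimethoxyphenyl)prop-2-yn-1-one | COCOc1ccc(OC)c(OC)c1C(=O)C#Cc1cc(OC)c(OC)c(OC)c1
F5 | step 2 | 6-bromo-2,3-dimethoxyphenol | COc1ccc(Br)c(O)c1OC
F6 | step 2 | (6-bromo-2,3-dimethoxyphenoxy)trimethylsilane | COc1ccc(Br)c(O[Si](C)(C)C)c1OC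
F7 | step 3 | 3,4-dimethoxyphenyl N-isopropylcarbamate | COc1ccc(OC(=O)NC(C)C)cc1OC
F8 | step 3 | 3,4-dimethoxyphenyl N-(tert-butyldimethylsilyl)-N-isopropylcarbamate | COc1ccc(OC(=O)N(C(C)C)[Si](C)(C)C(C)(C)C)cc1OC
F9 | step 3 | 3,4-dimethoxy-2-(trimethylsilyl)phenyl N-(tert-butyldimethylsilyl)-N-isopropylcarbamate | COc1ccc(OC(=O)N(C(C)C)[Si](C)(C)C(C)(C)C)c([Si](C)(C)C)c1OC
F10 | step 3 | 3,4-dimethoxy-2-(trimethylsilyl)phenyl N-isopropylcarbamate | COc1ccc(OC(=O)NC(C)C)c([Si](C)(C)C)c1OC
F11 | step 3 | 3,4-dimethoxy-2-(trimethylsilyl)phenol | COc1ccc(O)c([Si](C)(C)C)c1OC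
F12 | step 3 | 3,4-dimethoxy-2-(trimethylsilyl)phenyl trifluoromethanesulfonate | COc1ccc(OS(=O)(=O)C(F)(F)F)c([Si](C)(C)C)c1OC
A1 | direct plan | 1-(2-hydroxy-5-methoxyphenyl)ethan-1-one | CC(=O)c1cc(OC)ccc1O
A2 | direct plan | 3,4,5-trimethoxybenzaldehyde | COc1cc(C=O)cc(OC)c1OC
A3 | direct plan | (E)-1-(2-hydroxy-5-methoxyphenyl)-3-(3,4,5-trimethoxyphenyl)prop-2-en-1-one | COc1ccc(O)c(C(=O)/C=C/c2cc(OC)c(OC)c(OC)c2)c1
A4 | direct plan | 6-methoxy-2-(3,4,5-trimethoxyphenyl)-4H-chromen-4-one | COc1ccc2oc(-c3cc(OC)c(OC)c(OC)c3)cc(=O)c2c1
A5 | direct plan | N-methoxy-N-(phenylsulfonyl)benzenesulfonamide | CON(S(=O)(=O)c1ccccc1)S(=O)(=O)c1ccccc1
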